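The data are simulated for an exercise, noise included.

Time is what this flask is given: 2.5 min, while the readings so far stop at 90.0 s.

| flask | left-handed substrate | right-handed substrate | solid reagent | remark | time |
|---|---|---|---|---|---|
| east | 0.050 M | 0.050 M | 1.2 equiv | run made earlier |  |
| south | 0.075 M | 0.075 M | 1.2 equiv | run made earlier |  |
| north-west | 0.10 M | 0.10 M | 2.4 equiv | run made earlier |  |
| flask | 0.10 M | 0.10 M | 1.20 equiv |  | 2.5 min |

- east (time / s: right-handed substrate / %, left-handed substrate / %, left-handed product / %): 15.0: 50.2, 49.8, 0.1; 30.0: 49.6, 48.9, 1.1; 50.0: 49.4, 47.5, 2.5; 60.0: 47.8, 46.6, 2.6; 80.0: 49.0, 45.9, 3.5; 90.0: 48.4, 44.5, 4.6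
- south (time / s: right-handed substrate / %, left-handed substrate / %, left-handed product / %): 10.0: 51.4, 49.3, 1.2; 12.0: 50.8, 49.6, 0; 20.0: 50.0, 50.8, 0.3; 30.0: 49.6, 49.1, 0; 50.0: 49.8, 48.1, 2.2; 90.0: 48.6, 44.9, 5.2
- north-west (time / s: right-handed substrate / %, left-handed substrate / %, left-handed product / %): 10.0: 50.3, 49.4, 0.6; 25.0: 50.6, 49.1, 0.5; 40.0: 49.2, 49.4, 1.9; 60.0: 48.8, 47.4, 3.3; 90.0: 47.6, 45.0, 5.0

(standard deviation of a reading: 0.5 percentage points)

- partner is single-handed; left-handed substrate and right-handed substrate are mirror images of each other, charged as a racemate, each of them at the stated concentration
- solid reagent is a solid; its amount is given per volume of the solution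
- at the start none of the solid reagent is in solution
- the handed part of partner does not stay in what it makes, so the products of the two hands are mirror images too

- whether the excess of right-handed substrate over left-handed substrate among what is left of the two reaches 95% by 2.5 min (no / yes)
- the highest excess of right-handed substrate over left-handed substrate among what is left of the two up to 2.5 min

The bench rule for a racemate says to charge one equivalent of reagent per fast hand, so that the fast hand goes and the slow hand stays. In the runs so far the left-handed substrate (the left hand) falls faster than the right-handed substrate (the right hand), and the flask holds 1.20 equiv on the left hand, so the rule promises a high excess. To test this we work with the fraction of each hand left. At 90.0 s the east, south and north-west runs average 89.6% of the left hand and 96.4% of the right. If both hands react first-order with the same partner, ln(fraction of left left) over ln(fraction of right left) stays constant. This ratio is the selectivity factor, s, which reads 3.00, a rough reading given a scatter of 0.5 percentage points.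

An excess of 95% means 39.0 times as much right as left. With s, that needs 0.409% of the left hand and 15.9% of the right, so 91.8% of both hands must react. At one partner per substrate, the charge pays for 60.0%. The rule stops here: the right hand goes too, and on the way to that excess the solid reagent is the limiting reagent. We say no.

The forecast also says no, with a top of 7%, the excess “still rising at the end”.

The flask gives no, with a top of 5.53%.

    partner + right-handed substrate → right-handed product (k = 0.0326 /M/s)
    2 partner → self-condensation product (k = 0.191 /M/s)
    left-handed product ⇌ right-handed product (k = 0.0128 /s)
    partner + left-handed substrate → left-handed product (k = 0.0728 /M/s)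
    solid reagent ⇌ partner, rate k5*(cs5 - [partner]) while solid is left; crystals form when [partner] > cs5 (solubility = 39.0 mM, k = 0.0224 /s)

At 2.50 min the flask keeps 82% of its left hand, which s turns into an excess of 6.61%, against the 5.53% it shows. The excess stays low in part because partner also makes right-handed product and in part because of the time given: without that step it is 10.6% at 2.50 min, and with ten times the time it is 15.6%.

In the neighbour flask, with the same charge but read at 6.0 min, 61% of the left hand remains, and s gives 16.3%. The computed top there is 13.6%.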